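All runs are simulated with made-up constants; scatter was added.

Start from what is left: at 30.0 min the blue run still holds 64.8% of its substrate and the violet run 69.7%, and from that leftover you can begin to reckon the new flasks.

| flask | substrate | gas | remark | time |
|---|---|---|---|---|
| blue | 0.087 M (fed, over 15 min) | 4.8 mM (held) | run made earlier; the fed solution adds 0.10 times the starting volume |  |
| violet | 0.17 M (fed, over 15 min) | 4.8 mM (held) | run made earlier; the fed solution adds 0.10 times the starting volume |  |
| noon | 0.060 M | 4.8 mM | everything together at the start, the whole solution of substrate included, so that from the start the volume is larger by 0.10 times the starting volume | 20 min |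
| dusk | 0.12 M (fed, over 15 min) | 4.8 mM (held) | the fed solution adds 0.10 times the starting volume | 30 min |

- blue (time / min: first product / %, substrate / %): 2.50: 1.7, 16.1; 6.00: 1.7, 37.7; 12.0: 7.8, 71.1; 30.0: 25.6, 64.8
- violet (time / min: first product / %, substrate / %): 2.50: 0.7, 15.5; 6.00: 3.0, 37.8; 12.0: 7.8, 71.5; 30.0: 20.4, 69.7

(scatter of a reading: 1 percentage point)

- charges are per starting volume, the dose included; the dosed solution carries all of it
- at the start none of the gas is in solution
- percentages count the whole charge, also what has not yet gone in

1. the flask that ends with the higher amount of first product, in percent of the substrate charged, or "neither" when 2 percentage points or less lies between them (noon / dusk / neither)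
2. final first product, as a percentage of the substrate charged, in noon
3. final first product, as a percentage of the substrate charged, in dusk

Run blue slowly. In the first instants, at 2.50 min, 16.7% of the charge has gone in and the substrate reads 16.1%, nearly all of that, while first product reads 1.7% against a scatter of 1 percentage point. In the middle, at 12.0 min, 80.0% has gone in and substrate plus first product come to 78.9%, so the balance still closes within the scatter. At the end, at 30.0 min, that sum is 90.4%, so something unread has begun to take material. I therefore call the share of consumed substrate still standing as first product the kept share, which reads 72.7% in blue and 67.3% in violet.

A steady feed puts the average portion in after half the dosing time, so in a fed run that portion has had 22.5 min by 30 min. Dividing the logarithm of charged over left by this time gives the pseudo-first-order loss constant k, the fraction of substrate consumed per minute, which as a reading with the scatter of its readings stands at 0.0193 min⁻¹ in blue and 0.0160 min⁻¹ in the richer violet. The exposure is k times that time, and the leftover is its negative exponential.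

My own reckoning takes blue's values for noon, whose charge of 0.060 M lies nearer blue's 0.087 M. Its whole 20 min counts, so the exposure is 0.386, the leftover 68.0%, and first product 23.3%. Dusk lies between the runs, so I take the means: k is 0.0177 min⁻¹, the exposure 0.398, the leftover 67.1%, and first product 23.0%. The gap of 0.30 points is less than the margin of 2 points, so my reckoning says neither.

The forecast, “Treating each fed run as a batch delayed by 7.5 min”, says neither, with 25% for noon and 23.5% for dusk, so its noon stands 1.7 points above mine.

The flasks give 23.1% in noon and 22.5% in dusk, so the outcome is neither.

    substrate + partner → first product + released group (k = 0.0880 M⁻¹ s⁻¹)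
    gas ⇌ partner, rate k2*(csat - [partner]) (kL = 0.0230 s⁻¹)
    partner + first product → bis adduct + released group (k = 0.0990 M⁻¹ s⁻¹)
    first product → over-reaction product (k = 2.40 × 10⁻⁴ s⁻¹)

Noon holds 66% of its substrate after 20.0 min and dusk 66% after 30.0 min, against the leftovers of 68.0% and 67.1% reckoned above. Take noon instead at 8.0 min, with amounts and temperature held: blue's constant gives an exposure of 0.154 and a leftover of 85.7%, and that flask holds 86% of its substrate.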